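If the two substrates never exchanged, each hand of product would stop at half of the charge; that symmetric stop is the zero of the scale for this flask.

| flask | left-handed substrate | right-handed substrate | partner | free catalyst | precatalyst | impurity | remark | time |
|---|---|---|---|---|---|---|---|---|
| green | 0.054 M | 0.054 M | 0.119 M | 2.7 mM | 2.9 mM | 1.6 mM | the very flask that is asked about, followed so far |  |
| flask | 0.054 M | 0.054 M | 0.119 M | 2.7 mM | 2.9 mM | 1.6 mM |  | 80 min |

green run (percent of the left-handed substrate and right-handed substrate together charged)

| time / min | left-handed product / % | right-handed product / % |
|---|---|---|
| 8.00 | 39.0 | 5.8 |
| 15.0 | 46.2 | 7.4 |
| 25.0 | 53.4 | 12.4 |
| 30.0 | 53.3 | 11.6 |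

(scatter of a reading: 1 percentage point)

- free catalyst is single-handed; left-handed substrate and right-handed substrate are mirror images of each other, charged as a racemate, each of them at the stated concentration
- the analysis behind the earlier runs scatters by 1 percentage point, standard deviation
- an excess is the difference of the two amounts in percent of their sum
- an excess is below zero if the other one leads

- left-handed product and right-handed product together, in percent of the left-handed substrate and right-handed substrate charged together, at 80 min
- excess of left-handed product over right-handed product in the product at 80 min
- whether the exchange between left-handed substrate and right-handed substrate keeps pace with the reaction: how far the product's excess at 80 min gets from its value without exchange to its value with instant exchange (above 80% keeps pace, below 20% hardly takes part, else lags behind)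

In the first 8.00 min the single-handed free catalyst takes the two hands at unequal speed. With exchange taken as negligible this early and each hand as a first-order loss, the selectivity factor s, the log of the fraction of left-handed substrate remaining over the log of the fraction of right-handed substrate remaining, reads 12.3. This is a reading, and the small right-handed figure carries the scatter of 1 percentage point. Under instant exchange the hands would form product in the ratio s, so the excess would be s less one over s plus one, 84.9%. The first reading gives 74.1%, lower than that.

In the middle of the run, left-handed product reads 53.4% at 25.0 min and 53.3% at 30.0 min. The later reading is 3.3 points past the symmetric stop, so right-handed substrate must be feeding the left-handed hand. Yet the excess has fallen to 64.3%, further below 84.9%.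

If each product takes one partner, c(partner) has dropped from 0.119 M to 0.0489 M by 30.0 min. This reckoning commits to an excess under 64.3% at 80 min, and to "lags behind": exchange is visible, but the excess is falling away from its instant-exchange value.

The forecast gives 80%, 53% and lags behind, holding that “exchange limits the supply”. The flask gives 86.4%, 59.7% and lags behind.

    partner + free catalyst + left-handed substrate → free catalyst + left-handed product (k = 13.0 M⁻² s⁻¹)
    racemization catalyst + impurity → spent catalyst (k = 340 M⁻¹ s⁻¹)
    precatalyst → racemization catalyst (k = 0.00230 s⁻¹)
    left-handed substrate + racemization catalyst ⇌ right-handed substrate + racemization catalyst, rate k4*[racemization catalyst]*[left-handed substrate] forward; the back reaction follows from the equilibrium constant (k = 0.240 M⁻¹ s⁻¹)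
    partner + free catalyst + right-handed substrate → free catalyst + right-handed product (k = 0.980 M⁻² s⁻¹)

The flask's excess stands 49% of the way from its value without exchange to its value with instant exchange, and its left-handed product of 69.0% lies 19 points past the symmetric stop. The neighbouring flask, charged with 0.0064 M of impurity, holds 0% racemization catalyst at 80.0 min. Its left-handed substrate stands at 0.015% of own charge, and s, run backwards from that figure, gives 48.9% of its own charge for right-handed substrate, against 51% of own charge in that flask. There left-handed product stands at 50.0% and the excess at 34.6%.

(The runs were generated by integration with constants of no real substance; the scatter is artificial.)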